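**Retrosynthetic overview**
- Late stage: the 4'-O-MOM group is removed last; the C6 (E)-3-methylbut-1-enyl group comes from Suzuki coupling of a C6 iodide placed ortho to the chelated 5-OH; the C(CH3)2OH group comes from an acyl group (ester + 2 MeMgBr) that first serves as activating group and auxiliary anchor at the carbinol carbon.
- Key disconnection: the oxepine ring (C3–CH2–CH–O–C2'–C1'–C2) is cut at CH2–CH and at C2–C1', giving 3-(bromomethyl)chromone 4 (rings A and C) and the ring B glycolate imide 10 (chiral auxiliary, C1'–Br).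
- Enabling feature: the exocyclic CH2 on C3 of pyranone ring C is an allylic-type electrophile, and the neighbouring C2–H is the oxygen-flanked β-C–H of the enone that palladates readily. The 2'-oxygen of ring B holds the enolisable O–CH2–C(=O) carbon and the C1' bromide in a 1,4 relation that matches the 1,3 relation of CH2 and C2.
- Ring order: ring A (purchased) → ring C (step 1) → oxepine ring (step 7, ring B brought in preformed).

Key step: step 7

Remarks: flavone numbering is used for the tetracyclic compounds (O1, C2, C3, C4=O, C5–C8; C1'–C6' in ring B), and "oxepine-bridged" means that C3 and the 2'-oxygen are joined through CH2–CH(R), with CH bound to oxygen; boronate 16 is taken as commercially available.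

**Route**

Step 1
Reactants: 1 1-(2,6-dihydroxy-4-methoxyphenyl)ethan-1-one
Product: 2 5-hydroxy-7-methoxy-4-oxo-4H-chromene-3-carbaldehyde
Conditions: POCl3, DMF, 0 to 50 °C; then ice/H2O
Reagents that add atoms: N,N-dimethylformamide CN(C)C=O; water O
Why: Vilsmeier–Haack double formylation of the methyl ketone and cyclisation through one of the two equivalent phenols should give the 3-formylchromone directly, the symmetry of 1 removing any regiochemical question.

Step 2
Reactants: 2 5-hydroxy-7-methoxy-4-oxo-4H-chromene-3-carbaldehyde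
Product: 3 5-hydroxy-3-(hydroxymethyl)-7-methoxy-4H-chromen-4-one
Conditions: basic Al2O3, i-PrOH, 75 °C
Reagents that add atoms: none
Why: Meerwein–Ponndorf–Verley-type hydride transfer from 2-propanol on basic alumina should reduce only the aldehyde, a donor this mild leaving the vinylogous ester C2=C3–C4=O untouched.

Step 3
Reactants: 3 5-hydroxy-3-(hydroxymethyl)-7-methoxy-4H-chromen-4-one
Product: 4 3-(bromomethyl)-5-hydroxy-7-methoxy-4H-chromen-4-one
Conditions: CBr4, PPh3, CH2Cl2, 0 °C
Reagents that add atoms: tetrabromomethane BrC(Br)(Br)Br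
Why: Appel bromination converts the primary allylic-type alcohol under neutral conditions that the chelated, poorly nucleophilic 5-OH should not enter.

Step 4
Reactants: 5 4-bromobenzene-1,3-diol
Product: 6 2-bromo-5-(methoxymethoxy)phenol
Conditions: MOMCl (1.0 equiv), i-Pr2NEt, CH2Cl2, 0 °C
Reagents that add atoms: chloromethyl methyl ether COCCl
Why: Williamson-type O-alkylation should take place at the hydroxyl para to bromine, which is the less hindered one and is not flanked by the halogen, the regioisomer and the bis-ether being removed by chromatography.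

Step 5
Reactants: 6 2-bromo-5-(methoxymethoxy)phenol; 7 bromoacetic acid
Product: 8 2-[2-bromo-5-(methoxymethoxy)phenoxy]acetic acid
Conditions: NaOH (aq), 80 °C; then 1 M HCl to pH 3, 0 °C
Reagents that add atoms: none
Why: Williamson ether synthesis of the sodium phenoxide with sodium bromoacetate gives the aryloxyacetic acid, the base-stable MOM ether surviving if the acidification is kept cold and short.

Step 6
Reactants: 8 2-[2-bromo-5-(methoxymethoxy)phenoxy]acetic acid; 9 (R)-4-benzyloxazolidin-2-one
Product: 10 (R)-4-benzyl-3-{2-[2-bromo-5-(methoxymethoxy)phenoxy]acetyl}oxazolidin-2-one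
Conditions: Me3CCOCl, Et3N, THF, −20 °C; then 9, LiCl, −20 °C to rt
Reagents that add atoms: none
Why: N-acylation of the oxazolidinone by the mixed pivalic anhydride under LiCl/Et3N activation is a standard mild entry to glycolate imides, attack taking place at the less hindered carbonyl of the anhydride.

Step 7
Reactants: 10 (R)-4-benzyl-3-{2-[2-bromo-5-(methoxymethoxy)phenoxy]acetyl}oxazolidin-2-one; 4 3-(bromomethyl)-5-hydroxy-7-methoxy-4H-chromen-4-one
Product: 12 oxepine-bridged imide (5-hydroxy-7-methoxy-4'-(methoxymethoxy)flavone bridged C3–CH2–CH(R)–O–C2', R = C(=O)N of (R)-4-benzyl-2-oxooxazolidine, S at the bridge CH), via open-chain alkylated imide 11 (not isolated)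
Conditions: NaN(SiMe3)2 (2.1 equiv), THF, −78 °C, then 4, −78 to −40 °C; then Me3CCO2H, Me3CCO2K, Pd(OAc)2 (5 mol %), PCy3·HBF4 (10 mol %), DMA, 90 °C, same flask
Reagents that add atoms: none
Why: NaN(SiMe3)2 forms the sodium-chelated Z-enolate of glycolate imide 10 (the second equivalent only deprotonates the 5-OH of 4), and SN2 alkylation by the allylic-type bromide on the enolate face opposite the benzyl group of the (R)-auxiliary makes the CH2–CH bond and should set the (S) centre (Evans glycolate alkylation). In the same flask, zerovalent palladium formed from Pd(OAc)2 and PCy3 adds oxidatively to the C1'–Br bond of 11, pivalate-assisted concerted metalation–deprotonation takes place at C2–H of ring C, and reductive elimination makes the C2–C1' bond (intramolecular direct arylation; the pairing corresponds to known one-pot alkylation/direct-arylation annulations). The oxepine ring is thus closed in the second event as a formal 7-endo closure onto the C2=C3 bond through an eight-membered palladacycle, and no stereocentre is formed in this closure. Site selectivity rests on the saturated CH2–CH link, which leaves no other alkene or acidic C–H within reach of the aryl–palladium unit, and on the preference of aryl–palladium species for the β-carbon (C2) of the enone. The remaining selectivities are SN2 rather than SN2' attack on 4 (hard sodium enolate, primary bromide, low temperature) and retention of the new centre during the warm stage, which relies on the weak carboxylate base and on the A(1,3) strain that disfavours re-enolisation of α-substituted N-acyloxazolidinones.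

Step 8
Reactants: 12 oxepine-bridged imide
Product: 13 oxepine-bridged methyl ester (R = CO2CH3, S)
Conditions: MeMgBr, MeOH (gives MeOMgBr), CH2Cl2, 0 °C; aq. NH4Cl
Reagents that add atoms: bromomagnesium methoxide CO[Mg]Br (made in the flask from MeMgBr and methanol CO)
Why: Transesterification with MeOMgBr attacks the chelation-activated exocyclic imide carbonyl and is too weakly basic to epimerise the α-aryloxy centre, the auxiliary being released for recovery.

Step 9
Reactants: 13 oxepine-bridged methyl ester
Product: 14 oxepine-bridged tertiary alcohol (R = C(CH3)2OH, S)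
Conditions: MeMgBr (5 equiv), THF, −20 to 0 °C; aq. NH4Cl
Reagents that add atoms: methylmagnesium bromide C[Mg]Br
Why: Double Grignard addition to the α-aryloxy ester gives the tertiary carbinol, while the first equivalent turns the 5-OH into a magnesium phenoxide whose chelate with C4=O should deactivate the vinylogous ester toward 1,2- and 1,4-addition; no stereocentre is created.

Step 10
Reactants: 14 oxepine-bridged tertiary alcohol
Product: 15 6-iodo derivative of 14
Conditions: BnMe3N·ICl2, CaCO3, CH2Cl2–MeOH, 20 °C
Reagents that add atoms: benzyltrimethylammonium dichloroiodate C[N+](C)(C)Cc1ccccc1.Cl[I-]Cl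
Why: Electrophilic aromatic iodination with the mild ICl2− reagent should go ortho to the free, chelated 5-OH on the phloroglucinol-type ring A (C6), since C8 is only para to that hydroxyl and ring B carries two ether oxygens conjugated with the pyranone.

Step 11
Reactants: 15 6-iodo derivative of 14; 16 (E)-4,4,5,5-tetramethyl-2-(3-methylbut-1-en-1-yl)-1,3,2-dioxaborolane
Product: 17 4'-O-MOM ether of the target
Conditions: PdCl2(dppf) (5 mol %), K2CO3, 1,4-dioxane–H2O, 80 °C
Reagents that add atoms: none
Why: Suzuki–Miyaura coupling of the aryl iodide with the (E)-alkenylboronate proceeds with retention of alkene geometry and tolerates the free phenol and the tertiary alcohol.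

Step 12
Reactants: 17 4'-O-MOM ether of the target
Product: 18 CNP0216454.2
Conditions: 1 M HCl, MeOH–THF, 45 °C
Reagents that add atoms: none
Why: Acid-catalysed acetal exchange removes the phenolic MOM ether under conditions too mild to ionise the tertiary alcohol (its cation would be destabilised by the adjacent C–O bond) or to hydrate the styrenyl alkene.

**Compound list**
1 | 1-(2,6-dihydroxy-4-methoxyphenyl)ethan-1-one | CC(=O)c1c(O)cc(OC)cc1O | starting material
2 | 5-hydroxy-7-methoxy-4-oxo-4H-chromene-3-carbaldehyde | COc1cc(O)c2c(c1)occ(C=O)c2=O | intermediate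
3 | 5-hydroxy-3-(hydroxymethyl)-7-methoxy-4H-chromen-4-one | COc1cc(O)c2c(c1)occ(CO)c2=O | intermediate
4 | 3-(bromomethyl)-5-hydroxy-7-methoxy-4H-chromen-4-one | COc1cc(O)c2c(c1)occ(CBr)c2=O | intermediate
5 | 4-bromobenzene-1,3-diol | Oc1ccc(Br)c(O)c1 | starting material
6 | 2-bromo-5-(methoxymethoxy)phenol | COCOc1ccc(Br)c(O)c1 | intermediate
7 | bromoacetic acid | OC(=O)CBr | starting material
8 | 2-[2-bromo-5-(methoxymethoxy)phenoxy]acetic acid | COCOc1ccc(Br)c(OCC(=O)O)c1 | intermediate
9 | (R)-4-benzyloxazolidin-2-one | O=C1OC[C@@H](Cc2ccccc2)N1 | starting material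
10 | (R)-4-benzyl-3-{2-[2-bromo-5-(methoxymethoxy)phenoxy]acetyl}oxazolidin-2-one | COCOc1ccc(Br)c(OCC(=O)N2[C@H](Cc3ccccc3)COC2=O)c1 | intermediate
11 | (R)-4-benzyl-3-{(S)-2-[2-bromo-5-(methoxymethoxy)phenoxy]-3-(5-hydroxy-7-methoxy-4-oxo-4H-chromen-3-yl)propanoyl}oxazolidin-2-one | COc1cc(O)c2c(c1)occ(C[C@@H](C(=O)N3[C@H](Cc4ccccc4)COC3=O)Oc3cc(OCOC)ccc3Br)c2=O | intermediate (not isolated)
12 | oxepine-bridged imide: 5-hydroxy-7-methoxy-4'-(methoxymethoxy)flavone bridged C3–CH2–CH(R)–O–C2', R = C(=O)N of (R)-4-benzyl-2-oxooxazolidine, (S) | COc1cc2oc3c(c(=O)c2c(O)c1)C[C@@H](C(=O)N4[C@H](Cc5ccccc5)COC4=O)Oc1cc(OCOC)ccc1-3 | intermediate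
13 | oxepine-bridged methyl ester: as 12 with R = CO2CH3, (S) | COc1cc2oc3c(c(=O)c2c(O)c1)C[C@@H](C(=O)OC)Oc1cc(OCOC)ccc1-3 | intermediate
14 | oxepine-bridged tertiary alcohol: as 12 with R = C(CH3)2OH, (S) | COc1cc2oc3c(c(=O)c2c(O)c1)C[C@@H](C(C)(C)O)Oc1cc(OCOC)ccc1-3 | intermediate
15 | 6-iodo derivative of 14, (S) | COc1cc2oc3c(c(=O)c2c(O)c1I)C[C@@H](C(C)(C)O)Oc1cc(OCOC)ccc1-3 | intermediate
16 | (E)-4,4,5,5-tetramethyl-2-(3-methylbut-1-en-1-yl)-1,3,2-dioxaborolane | CC(C)/C=C/B1OC(C)(C)C(C)(C)O1 | starting material
17 | 4'-O-MOM ether of the target: 6-[(E)-3-methylbut-1-en-1-yl] derivative of 14, (S) | COc1cc2oc3c(c(=O)c2c(O)c1/C=C/C(C)C)C[C@@H](C(C)(C)O)Oc1cc(OCOC)ccc1-3 | intermediate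
18 | CNP0216454.2: (S)-5,4'-dihydroxy-7-methoxy-6-[(E)-3-methylbut-1-en-1-yl]flavone with the C3–CH2–CH[C(CH3)2OH]–O–C2' oxepine bridge | COc1cc2oc3c(c(=O)c2c(O)c1/C=C/C(C)C)C[C@@H](C(C)(C)O)Oc1cc(O)ccc1-3 | target

**Step count and risks**
Total steps: 12. Longest linear sequence: 9 steps (steps 4, 5, 6, 7, 8, 9, 10, 11, 12; the branch through steps 1, 2, 3 is equally long).

Steps most likely to fail:

1. Step 7. During the warm palladium stage the α-aryloxy imide centre may lose configurational purity or the auxiliary may be cleaved, and residues of the first stage may slow the catalyst. The fallback separates the two bond formations and moves the arylation to a substrate without an enolisable centre. It sets out from 10 and 4: the alkylation alone (NaN(SiMe3)2, THF, −78 to −40 °C, aq. NH4Cl) gives the open-chain imide 11, now isolated. MeOMgBr (CH2Cl2–MeOH, 0 °C) then gives methyl (S)-2-[2-bromo-5-(methoxymethoxy)phenoxy]-3-(5-hydroxy-7-methoxy-4-oxo-4H-chromen-3-yl)propanoate F1, and MeMgBr (THF, −20 to 0 °C) gives (S)-3-{2-[2-bromo-5-(methoxymethoxy)phenoxy]-3-hydroxy-3-methylbutyl}-5-hydroxy-7-methoxy-4H-chromen-4-one F2. Intramolecular direct arylation (Pd(OAc)2, PCy3·HBF4, K2CO3, Me3CCO2H, DMA, 110 °C) closes the oxepine ring and comes back to the route at 14.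

2. Step 10. Iodination may be poorly site-selective, with attack at C8 or on ring B, or may run on to a second iodination. The fallback installs the side chain before ring B is present. It sets out from 3: BnMe3N·ICl2/CaCO3 (CH2Cl2–MeOH) gives 5-hydroxy-3-(hydroxymethyl)-6-iodo-7-methoxy-4H-chromen-4-one F3. Suzuki–Miyaura coupling with 16 (PdCl2(dppf), K2CO3, dioxane–H2O) gives (E)-5-hydroxy-3-(hydroxymethyl)-7-methoxy-6-(3-methylbut-1-en-1-yl)-4H-chromen-4-one F4, and CBr4/PPh3 gives (E)-3-(bromomethyl)-5-hydroxy-7-methoxy-6-(3-methylbut-1-en-1-yl)-4H-chromen-4-one F5. The one-flask alkylation/direct arylation of step 7 with 10 then passes through the open-chain 6-alkenyl alkylated imide F6, not isolated, to the 6-alkenyl oxepine-bridged imide F7. MeOMgBr gives the 6-alkenyl oxepine-bridged methyl ester F8, and MeMgBr comes back to the route at 17.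

3. Step 2. The aldehyde reduction may be accompanied by conjugate reduction or by opening of the pyranone ring. The fallback reaches the hydroxymethyl compound without passing through the aldehyde. It sets out from 1: DMF dimethyl acetal (toluene, 90 °C) gives (E)-1-(2,6-dihydroxy-4-methoxyphenyl)-3-(dimethylamino)prop-2-en-1-one F9, and HCl in MeOH cyclises it to 5-hydroxy-7-methoxy-4H-chromen-4-one F10. Morita–Baylis–Hillman hydroxymethylation at C3 with aqueous formaldehyde and Me3N comes back to the route at 3.

Further compounds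
F1 | step 7 | methyl (S)-2-[2-bromo-5-(methoxymethoxy)phenoxy]-3-(5-hydroxy-7-methoxy-4-oxo-4H-chromen-3-yl)propanoate | COc1cc(O)c2c(c1)occ(C[C@@H](C(=O)OC)Oc3cc(OCOC)ccc3Br)c2=O
F2 | step 7 | (S)-3-{2-[2-bromo-5-(methoxymethoxy)phenoxy]-3-hydroxy-3-methylbutyl}-5-hydroxy-7-methoxy-4H-chromen-4-one | COc1cc(O)c2c(c1)occ(C[C@@H](C(C)(C)O)Oc3cc(OCOC)ccc3Br)c2=O
F3 | step 10 | 5-hydroxy-3-(hydroxymethyl)-6-iodo-7-methoxy-4H-chromen-4-one | COc1cc2occ(CO)c(=O)c2c(O)c1I
F4 | step 10 | (E)-5-hydroxy-3-(hydroxymethyl)-7-methoxy-6-(3-methylbut-1-en-1-yl)-4H-chromen-4-one | COc1cc2occ(CO)c(=O)c2c(O)c1/C=C/C(C)C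
F5 | step 10 | (E)-3-(bromomethyl)-5-hydroxy-7-methoxy-6-(3-methylbut-1-en-1-yl)-4H-chromen-4-one | COc1cc2occ(CBr)c(=O)c2c(O)c1/C=C/C(C)C
F6 | step 10 | open-chain 6-alkenyl alkylated imide (6-alkenyl analogue of 11, not isolated) | COc1cc2occ(C[C@@H](C(=O)N3[C@H](Cc4ccccc4)COC3=O)Oc3cc(OCOC)ccc3Br)c(=O)c2c(O)c1/C=C/C(C)C
F7 | step 10 | 6-alkenyl oxepine-bridged imide (6-alkenyl analogue of 12) | COc1cc2oc3c(c(=O)c2c(O)c1/C=C/C(C)C)C[C@@H](C(=O)N4[C@H](Cc5ccccc5)COC4=O)Oc1cc(OCOC)ccc1-3
F8 | step 10 | 6-alkenyl oxepine-bridged methyl ester (6-alkenyl analogue of 13) | COc1cc2oc3c(c(=O)c2c(O)c1/C=C/C(C)C)C[C@@H](C(=O)OC)Oc1cc(OCOC)ccc1-3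
F9 | step 2 | (E)-1-(2,6-dihydroxy-4-methoxyphenyl)-3-(dimethylamino)prop-2-en-1-one | COc1cc(O)c(C(=O)/C=C/N(C)C)c(O)c1
F10 | step 2 | 5-hydroxy-7-methoxy-4H-chromen-4-one | COc1cc(O)c2c(c1)occc2=O
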